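Scaling the loss seen in zeta in proportion to the impurity is a trap: for north-west it gives a floor, not an estimate.

the same everywhere: starting material 0.43 M; coupling partner 0.774 M
- delta: protic impurity 0.013 M; run made earlier
- zeta: protic impurity 0.90 M; run made earlier
- south-east: protic impurity 0.0150 M; time 5.0 d
- west: protic impurity 0.0500 M; time 5.0 d
- north: protic impurity 0.150 M; time 5.0 d
- north-east: protic impurity 0.400 M; time 5.0 d
- north-west: protic impurity 1.20 M; time 5.0 d

| run | time / d | product / % |
|---|---|---|
| delta | 0.500 | 75.2 |
| delta | 1.04 | 93.1 |
| delta | 1.67 | 98.2 |
| delta | 2.08 | 99.2 |
| delta | 2.50 | 99.0 |
| zeta | 0.208 | 40.0 |
| zeta | 0.417 | 59.6 |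
| zeta | 0.625 | 67.6 |
| zeta | 1.25 | 79.4 |
| zeta | 2.50 | 83.9 |

(readings scatter by 1 percentage point)

- a step back or a flat step of under half a point counts as no turn
- "hardly changes" means that all values lie within two and a half points (for a concentration: within two and a half percent of the largest)

1. amount of product at the end, in percent of the starting material charged for south-east, west, north, north-east, north-west, in this order
2. how the row runs (rises all the way / rises, then falls / falls all the way / hardly changes / falls, then rises)

Delta nears completion, but zeta reads 83.9 % at 2.50 d. I assume that the coupling partner is spent one to one on the starting material and on the impurity, and that zeta has exhausted it by then, so the impurity has taken 0.413 M of partner there. The excess of partner, 0.344 M, is larger than the 0.150 M of impurity in north, so on this assumption south-east, west and north can convert fully. North-east, with 0.400 M, has a floor of 87.0 %.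

North-west carries more impurity than zeta, so I take zeta's reading as its ceiling, and proportional scaling of the loss gives a floor of 51.9 %. To tighten this, I assume that both reactions are first order in partner, so its concentration cancels from their ratio and time drops out. If U is the fraction of the charged starting material not yet product and h the fraction of impurity left, then h = U^s. Here s is the selectivity factor, the quenching constant over the coupling constant, read from zeta as 0.337.

Partner demanded is product made plus impurity quenched. In north-west, a yield of 0.7 of the charge demands 0.701 M, within the charge of 0.774 M. A trial yield of 79.4 % demands 0.836 M, beyond it. My bracket for north-west is therefore these two yields, and I expect the row to fall.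

The forecast gives 99.7 %, 99.5 %, 99 %, 97 % and 76 %, shape falls all the way, and holds that “Five days is long enough to reach the plateau in every run.” Its last value lies inside my bracket.

The flasks give 100 %, 100 %, 100 %, 98.8 % and 76.6 %, shape falls all the way; north-west also lies inside the bracket.

    starting material → intermediate (k = 0.760 h⁻¹)
    coupling partner + intermediate → product (k = 0.240 M⁻¹ h⁻¹)
    coupling partner + protic impurity → quenched reagent (k = 0.0660 M⁻¹ h⁻¹)

In south-east at 0.0381 d, the intermediate has a half-life of 0.16 d by coupling, while the partner has one of 31 d by quenching. In north-west at 5.00 d, 0.0062 % of the partner remains beside 23.4 % intermediate, and h = U^s with s = 0.337 gives 61.3 % of the impurity left against the simulated 63 %. In north-east, taking U as the 1.16 % intermediate, the same rule gives 22.3 % against the simulated 27 %.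

The numbers in the tables are calculated from invented constants.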